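**Strategy.** The target is cut at the C–C bond between the phenyl-bearing carbon of the central six-membered ring and the lactone carbon that carries the ring oxygen. The feature used is that the butenolide (lactone C=O, ring O, O-bearing enol carbon and the two alkene carbons) is one half of a diarylmaleic anhydride whose benzofuran-side carbonyl carbon has become that enol carbon. The precursor is thus a 3-(benzofuran-3-yl)-4-arylmaleic anhydride carrying a phenylacetyl group on benzofuran C2, with all three phenols as methyl ethers. In one operation the benzylic carbon of the ketone is acylated by the near anhydride carbonyl and water is lost, which closes the central ring and leaves the enol lactone in place.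

Key step: step 8

**Remarks on the chemistry.**
- The phenylacetyl group is placed on C2 while the benzofuran is still an electron-rich 3-alkyl heterocycle. Once the anhydride is attached, C2 would be the least reactive aromatic position in the molecule.
- The ketone is carried through the anhydride-forming condensation as a dioxolane. A free benzyl ketone next to an activated acetic acid side chain would instead undergo a six-membered Claisen closure.
- Methyl ethers are kept on all three phenols because they tolerate the strong-acid and Lewis-acid steps. They are removed at the end with an electrophilic reagent that does not open the enol lactone.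
- Assumption: the arylglyoxylic acid partner of the anhydride-forming step is a purchased starting material.

**Route**

Step 1
Reactants: 1 3,4-dimethoxyphenol; 2 ethyl 4-chloro-3-oxobutanoate
Product: 3 4-(chloromethyl)-6,7-dimethoxy-2H-chromen-2-one
Conditions: MeSO3H, 0 °C → rt
Reagents that add atoms: none
Why: Pechmann condensation: acid-catalysed transesterification and ring closure of the β-keto ester onto the phenol carbon ortho to OH and para to the 3-methoxy group (the other ortho site lies between two oxygen substituents) should give the 6,7-dimethoxycoumarin with the chloromethyl group intact.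

Step 2
Reactants: 3 4-(chloromethyl)-6,7-dimethoxy-2H-chromen-2-one
Product: 4 2-(5,6-dimethoxy-1-benzofuran-3-yl)acetic acid
Conditions: 1 M NaOH (aq), reflux; then HCl (aq)
Reagents that add atoms: sodium hydroxide, [Na+].[OH-]
Why: Base-induced ring contraction of a 4-(halomethyl)coumarin: hydroxide opens the lactone, the freed phenoxide displaces chloride in a 5-exo-tet Williamson closure, and the exocyclic alkene moves into the ring to give the aromatic benzofuran-3-acetic acid, whose C2 is the former CH2Cl carbon.

Step 3
Reactants: 4 2-(5,6-dimethoxy-1-benzofuran-3-yl)acetic acid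
Product: 5 methyl 2-(5,6-dimethoxy-1-benzofuran-3-yl)acetate
Conditions: MeOH, H2SO4 (cat.), reflux
Reagents that add atoms: methanol, CO
Why: Fischer esterification masks the carboxylic acid so that the Lewis-acid acylation and the ketalisation that follow are not disturbed by a free acid.

Step 4
Reactants: 5 methyl 2-(5,6-dimethoxy-1-benzofuran-3-yl)acetate; 6 phenylacetyl chloride
Product: 7 methyl 2-[5,6-dimethoxy-2-(2-phenylacetyl)-1-benzofuran-3-yl]acetate
Conditions: SnCl4, CH2Cl2, −20 → 0 °C
Reagents that add atoms: none
Why: Friedel–Crafts acylation should occur at C2, the most nucleophilic carbon of a 3-alkylbenzofuran, because attack there keeps the benzene ring aromatic and gives a C3 cation stabilised by the ring oxygen and by the para-related 6-methoxy group.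

Step 5
Reactants: 7 methyl 2-[5,6-dimethoxy-2-(2-phenylacetyl)-1-benzofuran-3-yl]acetate
Product: 8 methyl 2-[2-(2-benzyl-1,3-dioxolan-2-yl)-5,6-dimethoxy-1-benzofuran-3-yl]acetate
Conditions: TMSOCH2CH2OTMS, TMSOTf (cat.), CH2Cl2, −78 → −20 °C
Reagents that add atoms: 1,2-bis(trimethylsilyloxy)ethane, C[Si](C)(C)OCCO[Si](C)(C)C
Why: Noyori ketalisation is driven by irreversible formation of hexamethyldisiloxane and should therefore convert even this conjugated ketone at low temperature, removing the acidity of the benzylic CH2 for the next two steps.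

Step 6
Reactants: 8 methyl 2-[2-(2-benzyl-1,3-dioxolan-2-yl)-5,6-dimethoxy-1-benzofuran-3-yl]acetate
Product: 9 2-[2-(2-benzyl-1,3-dioxolan-2-yl)-5,6-dimethoxy-1-benzofuran-3-yl]acetic acid
Conditions: LiOH, THF/H2O, rt; then 1 M HCl to pH 3–4, 0 °C
Reagents that add atoms: lithium hydroxide, [Li+].[OH-]
Why: Ester saponification leaves the base-stable dioxolane untouched, and brief cold acidification should free the acid without cleaving the ketal.

Step 7
Reactants: 9 2-[2-(2-benzyl-1,3-dioxolan-2-yl)-5,6-dimethoxy-1-benzofuran-3-yl]acetic acid; 10 2-(4-methoxyphenyl)-2-oxoacetic acid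
Product: 12 3-[5,6-dimethoxy-2-(2-phenylacetyl)-1-benzofuran-3-yl]-4-(4-methoxyphenyl)furan-2,5-dione, via dioxolane-masked anhydride 11 (not isolated)
Conditions: Ac2O, Et3N, THF, 70 °C; then 2 M HCl (aq), THF, 45 °C
Reagents that add atoms: water, O
Why: Perkin-type condensation of an arylacetic acid with an arylglyoxylic acid (mixed anhydrides, aldol-type addition of the arylacetyl enolate to the keto group, cyclisation and dehydration) should give the cis-diarylmaleic anhydride directly, the masked ketone offering no acidic hydrogen, and aqueous acid then hydrolyses the dioxolane while any ring-opened maleic acid closes back to the anhydride.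

Step 8
Reactants: 12 3-[5,6-dimethoxy-2-(2-phenylacetyl)-1-benzofuran-3-yl]-4-(4-methoxyphenyl)furan-2,5-dione
Product: 14 γ-lactone of (2Z)-2-(2-hydroxy-7,8-dimethoxy-4-oxo-3-phenyldibenzo[b,d]furan-1(4H)-ylidene)-2-(4-methoxyphenyl)acetic acid (tri-O-methyl target), via hydroxybutenolide adduct 13 (not isolated)
Conditions: NaOAc, Ac2O, 100 °C
Reagents that add atoms: none
Why: Acetate reversibly enolises the benzylic CH2, which is activated by both the ketone and the phenyl ring, and the enolate carbon adds to the anhydride carbonyl attached to the benzofuran-bearing alkene carbon to give adduct 13, which loses water by E1cB elimination, either through its acetate or through its ring-opened keto-acid tautomer, which re-lactonises in Ac2O, so both channels should end in the same enol lactone. The closest known reaction type is the Perkin/Gabriel condensation of a cyclic anhydride with an active methylene compound to an ylidene lactone (alkylidenephthalide synthesis), here run intramolecularly. The one ring formed is the central six-membered carbocycle, closed in a 6-(enolendo)-exo-trig mode, and the five-membered lactone is the surviving half of the anhydride. No stereocentre is created, and the geometry of the new tetrasubstituted C=C is fixed because it is endocyclic in the six-membered ring. The selectivity needed is near versus far carbonyl and carbon versus oxygen of the enolate: the far carbonyl would require a seven-membered ring, whereas O-attack on the near carbonyl would also close a six-membered ring, but that enol ester is an activated acyl donor that reverts to the anhydride through its cis carboxylate under the acetate conditions, so the material should drain into the C-acylated, fully conjugated enol lactone.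

Step 9
Reactants: 14 tri-O-methyl target
Product: 15 γ-lactone of (2Z)-2-(2,7,8-trihydroxy-4-oxo-3-phenyldibenzo[b,d]furan-1(4H)-ylidene)-2-(4-hydroxyphenyl)acetic acid (CNP0139113.0)
Conditions: BBr3, CH2Cl2, −78 °C → rt; then H2O
Reagents that add atoms: none
Why: Electrophilic (Lewis-acid) cleavage of aryl methyl ethers by BBr3 should remove all three methyl groups, the catechol pair through a cyclic borate, while the enol lactone, which nucleophilic dealkylating agents would open, is left intact or re-closes on the acidic work-up.

**Compound list**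

1 | 3,4-dimethoxyphenol | COc1ccc(O)cc1OC | starting material
2 | ethyl 4-chloro-3-oxobutanoate | CCOC(=O)CC(=O)CCl | starting material
3 | 4-(chloromethyl)-6,7-dimethoxy-2H-chromen-2-one | COc1cc2oc(=O)cc(CCl)c2cc1OC | intermediate
4 | 2-(5,6-dimethoxy-1-benzofuran-3-yl)acetic acid | COc1cc2occ(CC(=O)O)c2cc1OC | intermediate
5 | methyl 2-(5,6-dimethoxy-1-benzofuran-3-yl)acetate | COC(=O)Cc1coc2cc(OC)c(OC)cc12 | intermediate
6 | phenylacetyl chloride | O=C(Cl)Cc1ccccc1 | starting material
7 | methyl 2-[5,6-dimethoxy-2-(2-phenylacetyl)-1-benzofuran-3-yl]acetate | COC(=O)Cc1c(C(=O)Cc2ccccc2)oc2cc(OC)c(OC)cc12 | intermediate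
8 | methyl 2-[2-(2-benzyl-1,3-dioxolan-2-yl)-5,6-dimethoxy-1-benzofuran-3-yl]acetate | COC(=O)Cc1c(C2(Cc3ccccc3)OCCO2)oc2cc(OC)c(OC)cc12 | intermediate
9 | 2-[2-(2-benzyl-1,3-dioxolan-2-yl)-5,6-dimethoxy-1-benzofuran-3-yl]acetic acid | OC(=O)Cc1c(C2(Cc3ccccc3)OCCO2)oc2cc(OC)c(OC)cc12 | intermediate
10 | 2-(4-methoxyphenyl)-2-oxoacetic acid | COc1ccc(C(=O)C(=O)O)cc1 | starting material
11 | 3-[2-(2-benzyl-1,3-dioxolan-2-yl)-5,6-dimethoxy-1-benzofuran-3-yl]-4-(4-methoxyphenyl)furan-2,5-dione | COc1ccc(C2=C(c3c(C4(Cc5ccccc5)OCCO4)oc4cc(OC)c(OC)cc34)C(=O)OC2=O)cc1 | intermediate (not isolated)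
12 | 3-[5,6-dimethoxy-2-(2-phenylacetyl)-1-benzofuran-3-yl]-4-(4-methoxyphenyl)furan-2,5-dione | O=C1OC(=O)C(c2c(C(=O)Cc3ccccc3)oc3cc(OC)c(OC)cc23)=C1c1ccc(OC)cc1 | intermediate (key-step precursor)
13 | hydroxybutenolide adduct: compound 14 with water added across the new C=C, OH on the lactone carbon that carries the ring oxygen and H on the phenyl-bearing carbon (diastereomer mixture at these two transient sp3 carbons, both lost on dehydration) | O=C1OC2(O)C(c3ccccc3)C(=O)c3oc4cc(OC)c(OC)cc4c3C2=C1c1ccc(OC)cc1 | intermediate (not isolated)
14 | γ-lactone of (2Z)-2-(2-hydroxy-7,8-dimethoxy-4-oxo-3-phenyldibenzo[b,d]furan-1(4H)-ylidene)-2-(4-methoxyphenyl)acetic acid | O=C1OC2=C(c3ccccc3)C(=O)c3oc4cc(OC)c(OC)cc4c3C2=C1c1ccc(OC)cc1 | intermediate (key-step product)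
15 | γ-lactone of (2Z)-2-(2,7,8-trihydroxy-4-oxo-3-phenyldibenzo[b,d]furan-1(4H)-ylidene)-2-(4-hydroxyphenyl)acetic acid | O=C1OC2=C(c3ccccc3)C(=O)c3oc4cc(O)c(O)cc4c3C2=C1c1ccc(O)cc1 | target

**Step count and risk**

Total step count: 9. Longest linear sequence: 9 steps (1 → 15).

Steps most likely to fail:

Step 8 (key step). Process at risk: the ketone enolate may be O-acetylated by the solvent anhydride, or may rest as the six-membered O-acyl enol ester, so that the C–C bond does not form. The fallback sets out from 12 and returns at 14, and replaces the anhydride electrophile with esters. Refluxing MeOH opens 12 to the half ester (2Z)-2-[5,6-dimethoxy-2-(2-phenylacetyl)-1-benzofuran-3-yl]-4-methoxy-3-(4-methoxyphenyl)-4-oxobut-2-enoic acid F1, drawn as the isomer from attack at the less hindered anisyl-side carbonyl; the other isomer converges. It is methylated in the same solution with TMSCHN2 to dimethyl (2Z)-2-[5,6-dimethoxy-2-(2-phenylacetyl)-1-benzofuran-3-yl]-3-(4-methoxyphenyl)but-2-enedioate F2. NaH in THF should then bring about a Dieckmann-type Claisen closure of the ketone enolate on the near ester (six-membered; the far ester would need seven) to methyl (2Z)-2-(2-hydroxy-7,8-dimethoxy-4-oxo-3-phenyldibenzo[b,d]furan-1(4H)-ylidene)-2-(4-methoxyphenyl)acetate F3. TsOH in hot toluene lactonises the enol hydroxyl of F3 onto the cis ester with loss of MeOH to give 14.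

Step 7. Process at risk: sluggish addition of the hindered arylacetyl component to the keto acid, with self-condensation of either acid or loss of the dioxolane in the hot anhydride medium. The fallback sets out from 8 and returns at 12, and uses a base-mediated maleimide condensation. Ammonolysis of 8 (NH3, MeOH, 60 °C) gives 2-[2-(2-benzyl-1,3-dioxolan-2-yl)-5,6-dimethoxy-1-benzofuran-3-yl]acetamide F4. Condensation with purchased methyl 2-(4-methoxyphenyl)-2-oxoacetate under KOtBu in THF should give 3-[2-(2-benzyl-1,3-dioxolan-2-yl)-5,6-dimethoxy-1-benzofuran-3-yl]-4-(4-methoxyphenyl)-1H-pyrrole-2,5-dione F5. KOH in aqueous EtOH hydrolyses the imide to dipotassium (2Z)-2-[2-(2-benzyl-1,3-dioxolan-2-yl)-5,6-dimethoxy-1-benzofuran-3-yl]-3-(4-methoxyphenyl)but-2-enedioate F6. Acidification with 2 M HCl closes the anhydride (passing through 11) and cleaves the dioxolane, arriving at 12.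

Step 4. Process at risk: attack of the acylium ion on the dimethoxybenzo ring (C7, between two oxygens) and decarbonylation of the phenylacetyl cation to a benzylating species. The fallback sets out from 5 and returns at 7. Vilsmeier–Haack formylation (POCl3, DMF), whose weaker electrophile cannot lose CO and should react only at the furan carbon, gives methyl 2-(2-formyl-5,6-dimethoxy-1-benzofuran-3-yl)acetate F7. BnMgCl in THF at −78 °C adds to the aldehyde in preference to the ester to give racemic methyl 2-[2-(1-hydroxy-2-phenylethyl)-5,6-dimethoxy-1-benzofuran-3-yl]acetate F8. F8 is oxidised at once with Dess–Martin periodinane to 7, before it can lactonise onto the neighbouring ester.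

**Further compounds**

F1 | step 8 | (2Z)-2-[5,6-dimethoxy-2-(2-phenylacetyl)-1-benzofuran-3-yl]-4-methoxy-3-(4-methoxyphenyl)-4-oxobut-2-enoic acid | OC(=O)/C(c1c(C(=O)Cc2ccccc2)oc2cc(OC)c(OC)cc12)=C(\C(=O)OC)c1ccc(OC)cc1
F2 | step 8 | dimethyl (2Z)-2-[5,6-dimethoxy-2-(2-phenylacetyl)-1-benzofuran-3-yl]-3-(4-methoxyphenyl)but-2-enedioate | COC(=O)/C(c1ccc(OC)cc1)=C(\C(=O)OC)c1c(C(=O)Cc2ccccc2)oc2cc(OC)c(OC)cc12
F3 | step 8 | methyl (2Z)-2-(2-hydroxy-7,8-dimethoxy-4-oxo-3-phenyldibenzo[b,d]furan-1(4H)-ylidene)-2-(4-methoxyphenyl)acetate | COC(=O)/C(c1ccc(OC)cc1)=C1\C(O)=C(c2ccccc2)C(=O)c2oc3cc(OC)c(OC)cc3c21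
F4 | step 7 | 2-[2-(2-benzyl-1,3-dioxolan-2-yl)-5,6-dimethoxy-1-benzofuran-3-yl]acetamide | NC(=O)Cc1c(C2(Cc3ccccc3)OCCO2)oc2cc(OC)c(OC)cc12
F5 | step 7 | 3-[2-(2-benzyl-1,3-dioxolan-2-yl)-5,6-dimethoxy-1-benzofuran-3-yl]-4-(4-methoxyphenyl)-1H-pyrrole-2,5-dione | COc1ccc(C2=C(c3c(C4(Cc5ccccc5)OCCO4)oc4cc(OC)c(OC)cc34)C(=O)NC2=O)cc1
F6 | step 7 | dipotassium (2Z)-2-[2-(2-benzyl-1,3-dioxolan-2-yl)-5,6-dimethoxy-1-benzofuran-3-yl]-3-(4-methoxyphenyl)but-2-enedioate | [K+].[K+].[O-]C(=O)/C(c1ccc(OC)cc1)=C(\C([O-])=O)c1c(C2(Cc3ccccc3)OCCO2)oc2cc(OC)c(OC)cc12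
F7 | step 4 | methyl 2-(2-formyl-5,6-dimethoxy-1-benzofuran-3-yl)acetate | COC(=O)Cc1c(C=O)oc2cc(OC)c(OC)cc12
F8 | step 4 | methyl 2-[2-(1-hydroxy-2-phenylethyl)-5,6-dimethoxy-1-benzofuran-3-yl]acetate (racemic) | COC(=O)Cc1c(C(O)Cc2ccccc2)oc2cc(OC)c(OC)cc12
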